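The single product in the maple flask peaked near 40.4% at 4.00 min and had sunk to 32.6% by 25.0 min while the substrate went on falling, so it was being made and lost at once. The asked flask is the maple flask itself, followed on to 30 min.

| setting | maple | oak | flask |
|---|---|---|---|
| substrate | 1 M | 1 M | 1.0 M |
| coupling partner | 0.80 equiv | 0.80 equiv | 0.800 equiv |
| temperature | 70 °C | 65 °C | 70 °C |
| remark | the very flask that is asked about, followed so far | run made earlier |  |
| time |  |  | 30 min |

| run | time / min | single product / % | substrate / % |
|---|---|---|---|
| maple | 2.00 | 39.1 | 47.0 |
| maple | 4.00 | 40.4 | 38.3 |
| maple | 6.00 | 39.6 | 34.5 |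
| maple | 12.0 | 37.1 | 28.1 |
| maple | 25.0 | 32.6 | 22.7 |
| oak | 2.00 | 35.2 | 54.7 |
| oak | 4.00 | 40.5 | 43.0 |
| oak | 6.00 | 40.2 | 38.9 |
| oak | 12.0 | 39.5 | 31.6 |
| oak | 25.0 | 33.6 | 25.7 |

(readings scatter by 0.5 percentage points)

- beta: at 30 min add coupling partner, 50.0% of the amount charged, then wait 1.0 h
- theta: at 30 min raise the temperature by 20 K, then wait 1.0 h
- gamma: at 30 min take out 90% of the single product then present, then wait 1.0 h
- epsilon: change nothing and wait 1.0 h more

- single product, in percent of the substrate first charged, at 30 min
- which option adds most single product ("none" when 2 percentage points or less is all one gets) (beta / theta / gamma / epsilon / none)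
- single product present, with what was taken out counted in, in percent of the substrate first charged, after gamma
- single product present, with what was taken out counted in, in percent of the substrate first charged, after epsilon

- single product that was removed still counts
- the analysis behind the earlier runs scatters by 0.5 percentage points, standard deviation
- candidate steps: coupling partner + single product <-> double product; coupling partner -> decomposition product; single product <-> isomer of the product; substrate + coupling partner -> single product
- additions bring no volume worth counting

So I solved the maple run at both ends. At the supply end the coupling partner is the limiting reagent: at 0.800 equiv it lets the substrate lose 80.0% of its charge, and the reading at 25.0 min showed 77.3% lost already. But of that loss 45 percentage points was no longer single product. To join the ends I carried one number, the share 0.422, which is [single product] divided by the substrate lost. That reading belongs to 25.0 min, and at 12.0 min the share had been 0.516. Share times ceiling gave me 33.7% for 30 min, but the share was still falling, so I took my figure as high.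

The forecast said 30.3%, lower than mine, chose gamma, and gave 42.5% after gamma and 24% after epsilon, holding that “Theta gives little”.

The flask gave 31.0%, then 47.2% after gamma and 29.6% after epsilon. The best option was theta, with a gain of 22 points against 16 points for gamma.

    coupling partner + single product ⇌ double product (K = 3.10 L mol⁻¹, k = 0.580 L mol⁻¹ min⁻¹, Ea = 69.0 kJ mol⁻¹, ΔH = −9.00 kJ mol⁻¹)
    coupling partner → decomposition product (k = 2.70 × 10⁻⁴ min⁻¹, Ea = 118 kJ mol⁻¹)
    single product ⇌ isomer of the product (K = 1.70, k = 0.0910 min⁻¹, Ea = 108 kJ mol⁻¹, ΔH = −64.0 kJ mol⁻¹)
    substrate + coupling partner → single product (k = 0.940 L mol⁻¹ min⁻¹, Ea = 76.0 kJ mol⁻¹)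
    (constants at 70 °C)

At 30 min the maple flask's share stood at 0.398. In the neighbouring flask with 0.480 equiv of coupling partner, 47.8% of the substrate was lost, and the share read earlier turns that into 20.2%, against 18.6% simulated. The share of the maple flask sank mainly because single product passed into isomer of the product, both ways: in the run with that step taken away, single product at 30 min stood at 74.2% instead of 31.0%.

(The numbers in the tables come from a simulation for substances that don't exist, and the scatter is random.)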